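## Structural features

The target is (2S,3S,3aS)-3a-allyl-5-methoxy-3-methyl-2-(3,4,5-trimethoxyphenyl)-3,3a-dihydrobenzofuran-6(2H)-one. Ring B (O1, C2, C3, C3a, C7a) is a five-membered cyclic ether fused through the C3a–C7a bond to ring A, a six-membered cross-conjugated dienone (C4=C5(OMe)–C6(=O)–C7=C7a). In ring A, O1–C7a=C7–C6=O is a vinylogous ester and C4=C5(OMe)–C6=O is a diosphenol methyl ether, so ring A is flat, fully oxidised and carries no stereochemical information. The three stereocentres are contiguous: C2 (benzylic ether, aryl), C3 (methyl) and C3a (all-carbon quaternary ring-fusion atom, allyl). Read from the SMILES, aryl and methyl are trans and methyl and allyl are trans, so aryl and allyl share one face and the C4 arm of ring A is cis to the methyl. The fragile groups are the benzylic C2–O1 bond next to an electron-rich arene (ionisation, hydrogenolysis), the enol-ether part of the vinylogous ester (acid), the allyl group on a dienone carbon (sigmatropic or acid-induced migration towards an aromatic ring) and the terminal alkene (radicals, oxidants). The real difficulty is the quaternary C3a, which must be set relative to C3 and C2 beside a ring that offers no handle, and the late placing of the C5 oxygen. The route exploits the fact that, with C7a read as a carbonyl, O1–C2–C3–C3a–C7a is a γ-butyrolactone and C4–C7 is a 3-oxobutyl chain on its α-carbon; on that rigid lactone the C2 centre can direct a methyl nucleophile to C3 and the new C3 methyl can direct an allyl electrophile to C3a.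

## Logic of the disconnections

**21 back to 17.** The O–CH3 bond, the C5–O bond and the C4=C5 unsaturation are removed, passing through 20, 19 and 18. The cut is made there because C5 is the only enolisable position of 17, so its oxygen can be added last by enolate chemistry. The gain is a ring A that needs no oxygen at C5 while the skeleton is built. The demand is that hydroxylation, oxidation and methylation are mild enough for the allyl dienone and the benzylic ether.

**17 back to 15 and 14.** The enol ether O1–C7a is traced to the hydroxy diketone 16, and the C7–C7a bond of 16 is cut as a Claisen condensation, which leads to 15 and, with the ketone masked, to 14. Ring A disappears and becomes a four-carbon chain on a lactone that still holds all three stereocentres. The forward step needs the methyl-side enolate to acylate a lactone carbonyl flanked by a quaternary carbon, and an acid closure that does not ionise C2.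

**14 back to 11, 12 and a methyl cuprate.** The C3–CH3 and C3a–CH2(allyl) bonds (target numbering) are cut in one operation. This is the strategic cut: two stereocentres, one of them quaternary, fall away and a planar butenolide with one stereocentre remains. The forward step needs anti addition to the aryl-bearing face, then C-allylation anti to the new methyl, without loss of the acidic C5–H centre of 11.

**11 back to 9, then to 7 and 8.** The ring double bond is traced to the sulfoxide 10 and the sulfide 9, and the bond between the lactone α-carbon and the side-chain CH2 is cut. Sulfur serves twice: it acidifies the α-position for alkylation and later leaves to create the alkene. The demand is elimination into the ring, not into the side chain, under conditions that do not racemise 11.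

**7 back to 4 and 5.** The lactone Cα–Cβ bond (C3a–C3 of the target) and the acyl–oxygen bond are cut. This gives an oxirane whose single stereocentre becomes C2 of the target and a two-carbon acid that brings sulfur with it. The forward step needs attack at the CH2 carbon of 4 only. The oxirane required is (R): the benzylic centre is not touched, but the CH2 arm drops below aryl in priority once it carries carbon in place of oxygen, so (R)-4 leads to the (S) lactones.

**4 back to 2 and 1.** The oxirane C–O bond, the carbinol C–H bond and the C–Br bond are cut. All absolute stereochemistry then rests on one catalytic ketone reduction of a simple α-bromo ketone made from a cheap acetophenone.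

## Other disconnections considered

**Alternative 1:** The cut removes C2–C3 and O1–C2 of ring B from an aromatic ring A, and the C3a–allyl bond becomes a separate, later cut. In the forward sense base would expel sulfinate from phenol A1 to give an ortho-quinone methide. The ylide from sulfonium salt A2 would add to its exocyclic carbon (C3) and the phenoxide would displace the sulfide at C2, giving the trans dihydrobenzofuran A3. Debenzylation to phenol A4 and a dearomatising allylation with 12 at C3a, para to the C6 hydroxyl, would finish the target.
- In favour: two simple arenes are joined convergently, ring B and both C2 and C3 arise in one step, and the trans geometry follows from the backside displacement. The intermediates are robust aromatics. If every step held, the step count would be lower than in the chosen plan, so on step economy this alternative is the better one.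
- Against: A2 is achiral, so a single enantiomer would need a chiral sulfide or catalyst in its place. The hardest element, the quaternary C3a, is postponed to the alkylation of an ambident phenolate, where O-allylation and the free ortho carbon C7 compete with the hindered para carbon. Hydrogenolysis of the benzyl ether also has to spare the benzylic C2–O1 bond.
- Comparison: on the C2/C3 trans relationship the two plans are equal, and the C3 methyl would steer the allyl anti in both. Mechanistically the chosen plan alkylates a lactone enolate with one nucleophilic carbon, whereas here the site selectivity itself is uncertain.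

**Alternative 2:** The cut is the C3a–C7a bond, so ring A comes from a four-carbon cyclobutenone unit and an alkenyl side chain. Heating cyclobutenone A5 should open the four-membered ring to a dienylketene, which closes by a 6π electrocyclisation onto the disubstituted alkene terminus to give dienone A6. Desilylation and acid would then close ring B at C7a with loss of the isopropyl group from the vinylogous ester.
- In favour: ring A appears with the C5 methoxy group and the C6 oxygen already in place, so the three late oxidation-level steps of the chosen plan are not needed; on oxidation-state economy this alternative is better. The key step is neutral and thermal, and a pericyclic closure is little affected by crowding at the quaternary carbon.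
- Against: the configuration at C3a depends on which helical sense of the dienylketene closes, biased only by the neighbouring acyclic C3 centre. The side chain must be made as a stereodefined trisubstituted vinyl metal that already carries C2 and C3. Addition to an unsymmetrical cyclobutenedione and methylation of a tertiary alkoxide add further selectivity problems, and the final acid closure exposes a free benzylic alcohol.
- Comparison: both plans obtain C2 and C3 before the ring-forming event, so they are equal there. For C3a the chosen plan uses 1,2-induction on a rigid ring and is the more secure. In step count the alternative is at best equal.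

**Alternative 3:** The cut is O1–C7a. The side-chain hydroxyl of the prochiral dienone A7 would add to the β-carbon of one of its two diastereotopic enone arms, giving the cis-fused adduct A8; the choice of arm decides C3a.
- In favour: one mild catalytic step closes ring B and fixes C3a with no atoms wasted, and the reversibility allows equilibration. A7 might be reached quickly by dearomatising a para-substituted phenol, so up to the bicyclic core this plan is the better one on step economy.
- Against: the choice between the arms depends on whether the C3 methyl prefers to sit cis to the allyl CH2 or to the ring carbon C4, two groups of similar size, so selectivity for the required isomer is doubtful. A8 lacks both the C7=C7a double bond and the C5 oxygen. The dehydrogenation needs enolisation towards C7, which invites retro-oxa-Michael opening.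
- Comparison: both plans must oxygenate C5 late and are equal on that point. The chosen plan reaches the vinylogous ester level directly from the Claisen condensation and sets C3a in a kinetic, irreversible alkylation, so it is the better one on stereocontrol and on the number of oxidation-level changes.

Key step: step 6

Remark on the chemistry: 6, 7, 9 and 10 are carried as mixtures at the sulfur-bearing carbon and 18 as a mixture at C5, because these centres become trigonal later. The C3a descriptor changes between 17 (S), 18 and 19 (R) and 20 and 21 (S) only through priority changes, not through any change in space.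

Step 1
Reactants: 1 3',4',5'-trimethoxyacetophenone
Product: 2 2-bromo-1-(3,4,5-trimethoxyphenyl)ethanone
Conditions: CuBr2 (2 equiv), EtOAc/CHCl3, reflux
Reagents that add atoms: CuBr2, Br[Cu]Br
Why: α-Bromination of an aryl methyl ketone through its enol; CuBr2 should stop at the monobromide and leave the acyl-deactivated arene alone. No stereocentre is formed.

Step 2
Reactants: 2 2-bromo-1-(3,4,5-trimethoxyphenyl)ethanone
Product: 4 (R)-2-(3,4,5-trimethoxyphenyl)oxirane, via bromohydrin 3 (not isolated)
Conditions: (R)-1-methyl-3,3-diphenyltetrahydro-1H,3H-pyrrolo[1,2-c][1,3,2]oxazaborole (10 mol %), BH3·SMe2, THF, 0 °C; MeOH; then 2 M NaOH, 0 °C to rt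
Reagents that add atoms: none
Why: Corey–Bakshi–Shibata reduction: the ketone binds the catalyst boron with the aryl group turned away and hydride from the coordinated borane is delivered to one face, which with the (R) catalyst should give (R)-3 (spatially the same sense as for alkyl aryl ketones, descriptor R because CH2Br outranks aryl). Hydroxide then closes the oxirane by intramolecular SN2 at CH2, so the stereocentre is not touched.

Step 3
Reactants: 4 (R)-2-(3,4,5-trimethoxyphenyl)oxirane; 5 (phenylthio)acetic acid
Product: 7 (5S)-3-(phenylthio)-5-(3,4,5-trimethoxyphenyl)dihydrofuran-2(3H)-one (C3 epimers), via hydroxy acid 6 (not isolated)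
Conditions: 5, LiN(iPr)2 (2.1 equiv), THF, −78 to 0 °C; 4, 0 °C to rt; 1 M HCl; then TsOH (cat.), CH2Cl2, rt
Reagents that add atoms: none
Why: Oxirane opening by a carboxylic acid dianion followed by lactonisation: the soft sulfur-stabilised carbanion should attack the unhindered CH2 carbon by SN2, so the benzylic C–O bond and its configuration are kept (the descriptor becomes S only because the CH2 arm now ranks below aryl). The γ-hydroxy acid closes by acyl substitution under mild acid.

Step 4
Reactants: 7 (5S)-3-(phenylthio)-5-(3,4,5-trimethoxyphenyl)dihydrofuran-2(3H)-one (C3 epimers); 8 2-(2-bromoethyl)-2-methyl-1,3-dioxolane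
Product: 9 (5S)-3-[2-(2-methyl-1,3-dioxolan-2-yl)ethyl]-3-(phenylthio)-5-(3,4,5-trimethoxyphenyl)dihydrofuran-2(3H)-one (C3 epimers)
Conditions: LiN(iPr)2, THF, −78 °C; 8, NaI (0.2 equiv), DMPU, −78 °C to rt
Reagents that add atoms: none
Why: Enolate alkylation: the sulfur-stabilised lactone enolate is only moderately basic and should displace the primary bromide (iodide formed in situ by Finkelstein exchange) in preference to elimination. The configuration at C3 is irrelevant because this carbon becomes trigonal in step 5.

Step 5
Reactants: 9 (5S)-3-[2-(2-methyl-1,3-dioxolan-2-yl)ethyl]-3-(phenylthio)-5-(3,4,5-trimethoxyphenyl)dihydrofuran-2(3H)-one (C3 epimers)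
Product: 11 (S)-3-[2-(2-methyl-1,3-dioxolan-2-yl)ethyl]-5-(3,4,5-trimethoxyphenyl)furan-2(5H)-one, via sulfoxide 10 (not isolated)
Conditions: 3-chloroperbenzoic acid (1.0 equiv), CH2Cl2, −78 to 0 °C; NaHCO3 wash; then toluene, 90 °C
Reagents that add atoms: none
Why: Sulfide oxidation and thermal syn-elimination of the sulfoxide: the ring CH2 offers a syn hydrogen to either sulfoxide epimer, and α-alkyl-α-sulfinyl γ-lactones normally eliminate into the ring to give the α-alkyl butenolide. The base-free medium should keep the acidic C5–H centre intact.

Step 6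
Reactants: 11 (S)-3-[2-(2-methyl-1,3-dioxolan-2-yl)ethyl]-5-(3,4,5-trimethoxyphenyl)furan-2(5H)-one; 12 allyl bromide
Product: 14 (3S,4S,5S)-3-allyl-4-methyl-3-[2-(2-methyl-1,3-dioxolan-2-yl)ethyl]-5-(3,4,5-trimethoxyphenyl)dihydrofuran-2(3H)-one, via lithium enolate 13 (not isolated)
Conditions: CuI, MeLi (2 equiv per Cu), Et2O, 0 °C; 11, Et2O/THF, −78 to −30 °C; then DMPU, 12 (5 equiv), −78 to 0 °C; aq. NH4Cl/NH3
Reagents that add atoms: lithium dimethylcuprate, [Li+].C[Cu-]C
Why: The cuprate forms a π-complex with the C3=C4 bond of 11 and transfers methyl to C4 (C3 of the target) through a formally trivalent σ-copper species and reductive elimination, giving the lithium enolate 13, whose α-carbon (C3a of the target) then displaces bromide from 12. The closest known reaction type is the tandem organocuprate conjugate addition and enolate alkylation (vicinal difunctionalisation) of γ-substituted butenolides and cyclopentenones. No ring is closed. The methyl-bearing centre is controlled by the C5 aryl group, which shields one face of the nearly planar butenolide so that the cuprate adds anti to it and gives the 4,5-trans (4S,5S) arrangement. The quaternary centre is controlled by the new methyl group: in the planar enolate the adjacent sp3 substituent dominates, so 12 should enter anti to methyl, which places allyl trans to methyl and cis to the more remote aryl group and leaves the side chain cis to methyl (3S). The step needs 1,4-addition to win over 1,2-addition and over removal of the acidic C5–H, which the soft, weakly basic cuprate at low temperature should secure. It also needs C- over O-allylation, which a lithium enolate with a soft allylic bromide in a dipolar cosolvent should secure. The two facial selectivities rest on the rigid five-membered ring, and the dioxolane, aryl ethers and lactone are inert to the reagents.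

Step 7
Reactants: 14 (3S,4S,5S)-3-allyl-4-methyl-3-[2-(2-methyl-1,3-dioxolan-2-yl)ethyl]-5-(3,4,5-trimethoxyphenyl)dihydrofuran-2(3H)-one
Product: 15 (3S,4S,5S)-3-allyl-4-methyl-3-(3-oxobutyl)-5-(3,4,5-trimethoxyphenyl)dihydrofuran-2(3H)-one
Conditions: 1 M HCl, THF, rt
Reagents that add atoms: water, O
Why: Acid-catalysed acetal hydrolysis through the oxocarbenium ion. The lactone has no α-hydrogen and the alkene and aryl ethers are stable to dilute acid at room temperature, so no stereocentre is at risk.

Step 8
Reactants: 15 (3S,4S,5S)-3-allyl-4-methyl-3-(3-oxobutyl)-5-(3,4,5-trimethoxyphenyl)dihydrofuran-2(3H)-one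
Product: 17 (2S,3S,3aS)-3a-allyl-3-methyl-2-(3,4,5-trimethoxyphenyl)-3,3a,4,5-tetrahydrobenzofuran-6(2H)-one, via hydroxy diketone 16 (not isolated)
Conditions: KOtBu (2.5 equiv), THF, 0 °C to rt; 1 M HCl; then TsOH (5 mol %), benzene, 40 °C, 4 Å sieves
Reagents that add atoms: none
Why: Intramolecular Claisen condensation: only the methyl-side enolate can reach the lactone carbonyl (six-membered ring; the internal enolate would need a four-membered one), and the 1,3-diketone is withdrawn as its enolate, as in the cyclisation of 2,2-disubstituted 5-oxohexanoates. On acidification the freed C2 hydroxyl adds to the C7a carbonyl (five-membered hemiketal) and loses water to give the vinylogous ester. No stereocentre is touched, and the 2,3-trans arrangement is also the more stable one.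

Step 9
Reactants: 17 (2S,3S,3aS)-3a-allyl-3-methyl-2-(3,4,5-trimethoxyphenyl)-3,3a,4,5-tetrahydrobenzofuran-6(2H)-one
Product: 18 (2S,3S,3aR)-3a-allyl-5-hydroxy-3-methyl-2-(3,4,5-trimethoxyphenyl)-3,3a,4,5-tetrahydrobenzofuran-6(2H)-one (C5 epimers)
Conditions: KN(SiMe3)2, THF, −78 °C; 2-(phenylsulfonyl)-3-phenyloxaziridine, −78 °C; aq. NH4Cl
Reagents that add atoms: 2-(phenylsulfonyl)-3-phenyloxaziridine, O=S(=O)(c1ccccc1)N1OC1c1ccccc1
Why: Kinetic α'-deprotonation of a vinylogous ester (C5 is the only enolisable position) and electrophilic hydroxylation of the enolate by the N-sulfonyloxaziridine. The new C5 centre is removed in step 10, so its configuration does not matter.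

Step 10
Reactants: 18 (2S,3S,3aR)-3a-allyl-5-hydroxy-3-methyl-2-(3,4,5-trimethoxyphenyl)-3,3a,4,5-tetrahydrobenzofuran-6(2H)-one (C5 epimers)
Product: 20 (2S,3S,3aS)-3a-allyl-5-hydroxy-3-methyl-2-(3,4,5-trimethoxyphenyl)-3,3a-dihydrobenzofuran-6(2H)-one, via diketone 19 (not isolated)
Conditions: 1,1,1-triacetoxy-1,1-dihydro-1,2-benziodoxol-3(1H)-one, NaHCO3, CH2Cl2, 0 °C to rt
Reagents that add atoms: none
Why: Dess–Martin oxidation of the α-hydroxy ketone to the 1,2-diketone 19, which can enolise only towards C4 and should settle as the hydrogen-bonded, cross-conjugated diosphenol 20. The neutral buffered conditions spare the alkene and the enol ether.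

Step 11
Reactants: 20 (2S,3S,3aS)-3a-allyl-5-hydroxy-3-methyl-2-(3,4,5-trimethoxyphenyl)-3,3a-dihydrobenzofuran-6(2H)-one
Product: 21 (2S,3S,3aS)-3a-allyl-5-methoxy-3-methyl-2-(3,4,5-trimethoxyphenyl)-3,3a-dihydrobenzofuran-6(2H)-one
Conditions: Me2SO4, K2CO3, acetone, rt
Reagents that add atoms: dimethyl sulfate, COS(=O)(=O)OC
Why: Williamson-type O-methylation of the acidic diosphenol with a hard methylating agent and a weak base, which should favour oxygen over C4. Room temperature avoids migration of the allyl group.

## Compound list

1 | 3',4',5'-trimethoxyacetophenone | CC(=O)c1cc(OC)c(OC)c(OC)c1 | starting material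
2 | 2-bromo-1-(3,4,5-trimethoxyphenyl)ethanone | BrCC(=O)c1cc(OC)c(OC)c(OC)c1 | intermediate
3 | (R)-2-bromo-1-(3,4,5-trimethoxyphenyl)ethanol | O[C@H](c1cc(OC)c(OC)c(OC)c1)CBr | intermediate (not isolated)
4 | (R)-2-(3,4,5-trimethoxyphenyl)oxirane | O1C[C@H]1c2cc(OC)c(OC)c(OC)c2 | intermediate
5 | (phenylthio)acetic acid | OC(=O)CSc1ccccc1 | starting material
6 | (4S)-4-hydroxy-2-(phenylthio)-4-(3,4,5-trimethoxyphenyl)butanoic acid (C2 epimers) | OC(=O)C(Sc1ccccc1)C[C@H](O)c1cc(OC)c(OC)c(OC)c1 | intermediate (not isolated)
7 | (5S)-3-(phenylthio)-5-(3,4,5-trimethoxyphenyl)dihydrofuran-2(3H)-one (C3 epimers) | O=C1O[C@H](c2cc(OC)c(OC)c(OC)c2)CC1Sc3ccccc3 | intermediate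
8 | 2-(2-bromoethyl)-2-methyl-1,3-dioxolane | CC1(CCBr)OCCO1 | starting material
9 | (5S)-3-[2-(2-methyl-1,3-dioxolan-2-yl)ethyl]-3-(phenylthio)-5-(3,4,5-trimethoxyphenyl)dihydrofuran-2(3H)-one (C3 epimers) | O=C1O[C@H](c2cc(OC)c(OC)c(OC)c2)CC1(CCC3(C)OCCO3)Sc4ccccc4 | intermediate
10 | (5S)-3-[2-(2-methyl-1,3-dioxolan-2-yl)ethyl]-3-(phenylsulfinyl)-5-(3,4,5-trimethoxyphenyl)dihydrofuran-2(3H)-one (mixture at C3 and S) | O=C1O[C@H](c2cc(OC)c(OC)c(OC)c2)CC1(CCC3(C)OCCO3)S(=O)c4ccccc4 | intermediate (not isolated)
11 | (S)-3-[2-(2-methyl-1,3-dioxolan-2-yl)ethyl]-5-(3,4,5-trimethoxyphenyl)furan-2(5H)-one | O=C1O[C@H](c2cc(OC)c(OC)c(OC)c2)C=C1CCC3(C)OCCO3 | intermediate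
12 | allyl bromide (3-bromoprop-1-ene) | C=CCBr | starting material
13 | lithium (4S,5S)-4-methyl-3-[2-(2-methyl-1,3-dioxolan-2-yl)ethyl]-5-(3,4,5-trimethoxyphenyl)-4,5-dihydrofuran-2-olate | [Li+].[O-]C1=C(CCC2(C)OCCO2)[C@H](C)[C@@H](c3cc(OC)c(OC)c(OC)c3)O1 | intermediate (not isolated)
14 | (3S,4S,5S)-3-allyl-4-methyl-3-[2-(2-methyl-1,3-dioxolan-2-yl)ethyl]-5-(3,4,5-trimethoxyphenyl)dihydrofuran-2(3H)-one | C=CC[C@]1(CCC2(C)OCCO2)C(=O)O[C@H](c3cc(OC)c(OC)c(OC)c3)[C@H]1C | intermediate
15 | (3S,4S,5S)-3-allyl-4-methyl-3-(3-oxobutyl)-5-(3,4,5-trimethoxyphenyl)dihydrofuran-2(3H)-one | C=CC[C@]1(CCC(C)=O)C(=O)O[C@H](c2cc(OC)c(OC)c(OC)c2)[C@H]1C | intermediate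
16 | (4S)-4-allyl-4-[(1S,2S)-1-hydroxy-1-(3,4,5-trimethoxyphenyl)propan-2-yl]cyclohexane-1,3-dione | C=CC[C@@]1(CCC(=O)CC1=O)[C@H](C)[C@H](O)c2cc(OC)c(OC)c(OC)c2 | intermediate (not isolated)
17 | (2S,3S,3aS)-3a-allyl-3-methyl-2-(3,4,5-trimethoxyphenyl)-3,3a,4,5-tetrahydrobenzofuran-6(2H)-one | C=CC[C@]12CCC(=O)C=C1O[C@H](c3cc(OC)c(OC)c(OC)c3)[C@H]2C | intermediate
18 | (2S,3S,3aR)-3a-allyl-5-hydroxy-3-methyl-2-(3,4,5-trimethoxyphenyl)-3,3a,4,5-tetrahydrobenzofuran-6(2H)-one (C5 epimers) | C=CC[C@]12CC(O)C(=O)C=C1O[C@H](c3cc(OC)c(OC)c(OC)c3)[C@H]2C | intermediate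
19 | (2S,3S,3aR)-3a-allyl-3-methyl-2-(3,4,5-trimethoxyphenyl)-3,3a-dihydrobenzofuran-5,6(2H,4H)-dione | C=CC[C@]12CC(=O)C(=O)C=C1O[C@H](c3cc(OC)c(OC)c(OC)c3)[C@H]2C | intermediate (not isolated)
20 | (2S,3S,3aS)-3a-allyl-5-hydroxy-3-methyl-2-(3,4,5-trimethoxyphenyl)-3,3a-dihydrobenzofuran-6(2H)-one | C=CC[C@]12C=C(O)C(=O)C=C1O[C@H](c3cc(OC)c(OC)c(OC)c3)[C@H]2C | intermediate
21 | (2S,3S,3aS)-3a-allyl-5-methoxy-3-methyl-2-(3,4,5-trimethoxyphenyl)-3,3a-dihydrobenzofuran-6(2H)-one | C=CC[C@]12C=C(OC)C(=O)C=C1O[C@H](c1cc(OC)c(OC)c(OC)c1)[C@H]2C | target

## Step count and least certain steps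

Total: 11 steps. Longest linear sequence: 11 steps, from 1 to 21; the route is linear and 5, 8 and 12 enter as purchased materials.

**Step 6 (key step).**
- Risk: conjugate addition to the α-substituted butenolide is slow, so removal of the doubly activated C5–H (giving an aromatic oxidofuran) may compete and erode enantiopurity. Allylation of the copper-containing tetrasubstituted enolate may also be slow enough for proton transfer, and the facial preference at C3a may be incomplete because the allyl group enters on the face of the remote aryl group.
- Fallback: it sets out from 11. Me2CuLi with Me3SiCl in THF at −78 °C should speed up the 1,4-addition and trap the enolate at once as the silyl ketene acetal F1, which is isolated. In a separate flask MeLi cleaves the O–Si bond to give copper-free 13, which is allylated with 12 in THF/DMPU. The fallback comes back to the route at 13 and so at 14.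

**Step 5.**
- Risk: elimination towards the side-chain CH2 in place of the ring CH2, or loss of configuration at C5 by tautomerisation of the product at 90 °C in the presence of the sulfenic acid by-product.
- Fallback: it sets out from 9. Bu3SnH and azobisisobutyronitrile in toluene remove sulfur homolytically to give the α-alkyl lactone F2. LiN(iPr)2 and PhSeBr at −78 °C give the α-phenylselanyl lactone F3. H2O2 with pyridine in CH2Cl2 at 0 °C gives the selenoxide F4, which eliminates below room temperature and returns to the route at 11.

**Step 4.**
- Risk: base-induced elimination of HBr from 8, or slow alkylation at a carbon that becomes quaternary, leaving 7 unchanged.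
- Fallback: it sets out from 7. Michael addition of its enolate (catalytic 1,8-diazabicyclo[5.4.0]undec-7-ene, THF) to but-3-en-2-one gives the 3-oxobutyl sulfide F5. Ethylene glycol with pyridinium p-toluenesulfonate in benzene under water removal then forms the dioxolane and returns to the route at 9.

**Step 3.**
- Risk: partial attack at the benzylic carbon of the oxirane, giving the regioisomeric lactone with inversion, or slow opening by the aggregated dianion.
- Fallback: it sets out from 2 and never forms an oxirane. The sodium enolate of methyl (phenylthio)acetate (NaH, THF, 0 °C) is alkylated by 2 to give the keto ester F6. The same (R)-oxazaborolidine with BH3·SMe2 reduces the aryl ketone to the hydroxy ester F7, which has the 4S configuration for the reason given in step 2. TsOH in CH2Cl2 lactonises F7 and returns to the route at 7.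

**Step 9.**
- Risk: addition of the enolate to the sulfonylimine formed from the oxidant, or incomplete enolisation, leaving mixtures that are hard to separate from 17.
- Fallback: it sets out from 17. Heating with tert-butoxybis(dimethylamino)methane in toluene gives the enaminone F8. Sensitised photo-oxygenation (O2, tetraphenylporphyrin, visible light, CH2Cl2, −78 °C) cleaves its exocyclic C=C bond to give 19, which enolises. The fallback comes back to the route at 20 and bypasses 18.

## Further compounds

F1 | step 6 | trimethyl{[(4S,5S)-4-methyl-3-[2-(2-methyl-1,3-dioxolan-2-yl)ethyl]-5-(3,4,5-trimethoxyphenyl)-4,5-dihydrofuran-2-yl]oxy}silane | C[Si](C)(C)OC1=C(CCC2(C)OCCO2)[C@H](C)[C@@H](c3cc(OC)c(OC)c(OC)c3)O1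
F2 | step 5 | (5S)-3-[2-(2-methyl-1,3-dioxolan-2-yl)ethyl]-5-(3,4,5-trimethoxyphenyl)dihydrofuran-2(3H)-one (C3 epimers) | O=C1O[C@H](c2cc(OC)c(OC)c(OC)c2)CC1CCC3(C)OCCO3
F3 | step 5 | (5S)-3-[2-(2-methyl-1,3-dioxolan-2-yl)ethyl]-3-(phenylselanyl)-5-(3,4,5-trimethoxyphenyl)dihydrofuran-2(3H)-one (C3 epimers) | O=C1O[C@H](c2cc(OC)c(OC)c(OC)c2)CC1(CCC3(C)OCCO3)[Se]c4ccccc4
F4 | step 5 | (5S)-3-[2-(2-methyl-1,3-dioxolan-2-yl)ethyl]-3-(phenylseleninyl)-5-(3,4,5-trimethoxyphenyl)dihydrofuran-2(3H)-one | O=C1O[C@H](c2cc(OC)c(OC)c(OC)c2)CC1(CCC3(C)OCCO3)[Se](=O)c4ccccc4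
F5 | step 4 | (5S)-3-(3-oxobutyl)-3-(phenylthio)-5-(3,4,5-trimethoxyphenyl)dihydrofuran-2(3H)-one (C3 epimers) | O=C1O[C@H](c2cc(OC)c(OC)c(OC)c2)CC1(CCC(C)=O)Sc3ccccc3
F6 | step 3 | methyl 4-oxo-2-(phenylthio)-4-(3,4,5-trimethoxyphenyl)butanoate | COC(=O)C(Sc1ccccc1)CC(=O)c1cc(OC)c(OC)c(OC)c1
F7 | step 3 | methyl (4S)-4-hydroxy-2-(phenylthio)-4-(3,4,5-trimethoxyphenyl)butanoate (C2 epimers) | COC(=O)C(Sc1ccccc1)C[C@H](O)c1cc(OC)c(OC)c(OC)c1
F8 | step 9 | (2S,3S,3aR)-3a-allyl-5-[(dimethylamino)methylidene]-3-methyl-2-(3,4,5-trimethoxyphenyl)-3,3a,4,5-tetrahydrobenzofuran-6(2H)-one | C=CC[C@]12CC(=CN(C)C)C(=O)C=C1O[C@H](c3cc(OC)c(OC)c(OC)c3)[C@H]2C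
A1 | alternative 1 | 5-(benzyloxy)-4-methoxy-2-[1-(4-methylphenylsulfonyl)ethyl]phenol (racemic) | CC(c1cc(OC)c(OCc2ccccc2)cc1O)S(=O)(=O)c1ccc(C)cc1
A2 | alternative 1 | dimethyl(3,4,5-trimethoxybenzyl)sulfonium bromide | C[S+](C)Cc1cc(OC)c(OC)c(OC)c1.[Br-]
A3 | alternative 1 | (2S,3S)-6-(benzyloxy)-5-methoxy-3-methyl-2-(3,4,5-trimethoxyphenyl)-2,3-dihydrobenzofuran | c12cc(OC)c(OCc3ccccc3)cc1O[C@H](c1cc(OC)c(OC)c(OC)c1)[C@H]2C
A4 | alternative 1 | (2S,3S)-5-methoxy-3-methyl-2-(3,4,5-trimethoxyphenyl)-2,3-dihydrobenzofuran-6-ol | c12cc(OC)c(O)cc1O[C@H](c1cc(OC)c(OC)c(OC)c1)[C@H]2C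
A5 | alternative 2 | 4-{2-[(1S,2S)-1-(tert-butyldimethylsilyloxy)-1-(3,4,5-trimethoxyphenyl)propan-2-yl]penta-1,4-dien-1-yl}-3-isopropoxy-4-methoxycyclobut-2-en-1-one | C=CCC(=CC1(OC)C(OC(C)C)=CC1=O)[C@H](C)[C@H](O[Si](C)(C)C(C)(C)C)c1cc(OC)c(OC)c(OC)c1
A6 | alternative 2 | (6S)-6-allyl-6-[(1S,2S)-1-(tert-butyldimethylsilyloxy)-1-(3,4,5-trimethoxyphenyl)propan-2-yl]-3-isopropoxy-4-methoxycyclohexa-2,4-dien-1-one | C=CC[C@@]1(C=C(OC)C(OC(C)C)=CC1=O)[C@H](C)[C@H](O[Si](C)(C)C(C)(C)C)c1cc(OC)c(OC)c(OC)c1
A7 | alternative 3 | 4-allyl-4-[(1S,2S)-1-hydroxy-1-(3,4,5-trimethoxyphenyl)propan-2-yl]cyclohexa-2,5-dien-1-one | C=CCC1(C=CC(=O)C=C1)[C@H](C)[C@H](O)c1cc(OC)c(OC)c(OC)c1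
A8 | alternative 3 | (2S,3S,3aR,7aR)-3a-allyl-3-methyl-2-(3,4,5-trimethoxyphenyl)-3,3a,7,7a-tetrahydrobenzofuran-6(2H)-one | C=CC[C@]12C=CC(=O)C[C@H]1O[C@H](c1cc(OC)c(OC)c(OC)c1)[C@H]2C
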